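The synthesis rests on cutting the dihydropyran ring of the 2,2-dimethylchroman across C3–C2 and O1–C8a, which uncovers acetone and an ortho-fluoroaryl methyl ketone. In the key step the ketone enolate adds to acetone (C3–C2) and the resulting tertiary alkoxide displaces fluoride at C8a (O1–C8a), closing the pyran ring in one operation. The step exploits the gem-dimethyl carbinol carbon C2 next to O1 as a latent acetone carbonyl, and a temporary C4 ketone, conjugated to ring B, that both acidifies C3 and activates C8a; it is reduced away afterwards. The isoflavone is then assembled by Suzuki coupling of the chroman bromide with a 3-iodochromone and debenzylation.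

Key step: step 2

Remark: chroman numbering (O1, C2, C3, C4, C4a, C5 to C8, C8a) is used for the pyran-fused ring B unit throughout, also in its open-chain precursors; benzyl ether 1 is assumed to be a purchasable building block.

Step 1
Reactants: 1 1-(benzyloxy)-4-bromo-2-fluorobenzene
Product: 3 1-[3-(benzyloxy)-6-bromo-2-fluorophenyl]ethan-1-one, via aryllithium 2 (not isolated)
Conditions: LDA, THF, −78 °C; then MeC(O)N(OMe)Me, −78 °C; aq. NH4Cl
Reagents that add atoms: N-methoxy-N-methylacetamide, CC(=O)N(C)OC
Why: Directed ortho-lithiation: the ring C–H flanked by F and Br is the most acidic site and should be removed by LDA at −78 °C, and acylation with the Weinreb amide stops at the ketone because the chelated tetrahedral adduct survives until work-up.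

Step 2
Reactants: 3 1-[3-(benzyloxy)-6-bromo-2-fluorophenyl]ethan-1-one; 4 acetone
Product: 7 8-(benzyloxy)-5-bromo-2,2-dimethylchroman-4-one, via lithium enolate 5 (not isolated), via lithium aldolate 6 (not isolated)
Conditions: LiN(SiMe3)2, THF, −78 °C; acetone (3 equiv), −78 °C; then DMPU, −78 → 50 °C
Reagents that add atoms: none
Why: LiN(SiMe3)2 forms the lithium enolate 5 at the methyl group (the future C3), which adds to the acetone carbonyl at −78 °C to give the chelated tertiary aldolate 6 (C3–C2 bond); on warming with DMPU this alkoxide attacks C8a, which is activated by the ortho C4 ketone, and fluoride leaves from the Meisenheimer adduct (O1–C8a bond). The closest known reaction types are the crossed aldol addition of a methyl ketone enolate to a ketone and the intramolecular SNAr of β-hydroxy ketone alkoxides onto 2-fluoroaryl ketones, run here as a tandem aldol–SNAr annulation. The pyranone ring closes in a 6-endo-trig addition–elimination, the attacked C8a=C4a bond lying inside the new six-membered ring. No stereocentre is formed because C2 carries two methyl groups. The step needs chemoselectivity for the fluorine-bearing over the bromine-bearing ortho carbon, which the much higher SNAr reactivity of aryl fluorides should secure, and it needs the reversible aldol to be drained forward, which excess acetone and the irreversible loss of LiF should secure.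

Step 3
Reactants: 7 8-(benzyloxy)-5-bromo-2,2-dimethylchroman-4-one
Product: 8 8-(benzyloxy)-5-bromo-2,2-dimethylchromane
Conditions: Et3SiH, TFA, CH2Cl2, 0 °C → rt
Reagents that add atoms: none
Why: Ionic hydrogenation (Et3SiH/TFA deoxygenation of an aryl ketone): the protonated C4 carbonyl and then the C4 benzylic cation, both stabilised by the ortho ring oxygen O1, accept hydride from the silane, while the aryl bromide and the benzyl ether should be inert at room temperature.

Step 4
Reactants: 9 1-(2,4,6-trihydroxyphenyl)ethan-1-one
Product: 10 1-[2,4-bis(benzyloxy)-6-hydroxyphenyl]ethan-1-one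
Conditions: BnBr (2.1 equiv), K2CO3, DMF, rt
Reagents that add atoms: benzyl bromide, BrCc1ccccc1
Why: Williamson etherification: the para hydroxyl and one ortho hydroxyl are benzylated, while the remaining ortho hydroxyl is held in a hydrogen bond to the acetyl carbonyl and should stay free.

Step 5
Reactants: 10 1-[2,4-bis(benzyloxy)-6-hydroxyphenyl]ethan-1-one
Product: 12 5,7-bis(benzyloxy)-3-iodo-4H-chromen-4-one, via enaminone 11 (not isolated)
Conditions: Me2NCH(OMe)2, toluene, 95 °C; evaporate; then I2, pyridine, CHCl3, rt
Reagents that add atoms: N,N-dimethylformamide dimethyl acetal, COC(OC)N(C)C; iodine, II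
Why: Enaminone formation by condensation of the methyl ketone with the formamide acetal, followed by iodine-triggered cyclisation: iodination of the enaminone α-carbon gives an iminium ion onto which the ortho phenol closes, and loss of dimethylamine gives the 3-iodochromone.

Step 6
Reactants: 8 8-(benzyloxy)-5-bromo-2,2-dimethylchromane; 12 5,7-bis(benzyloxy)-3-iodo-4H-chromen-4-one
Product: 14 5,7-bis(benzyloxy)-3-[8-(benzyloxy)-2,2-dimethylchroman-5-yl]-4H-chromen-4-one, via pinacol boronate 13 (not isolated)
Conditions: B2pin2, KOAc, Pd(dppf)Cl2, 1,4-dioxane, 90 °C; then 12, aq. K2CO3, 90 °C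
Reagents that add atoms: none
Why: One-pot Miyaura borylation and Suzuki–Miyaura coupling: zerovalent palladium inserts into the C5–Br bond of 8 and hands the aryl group to boron, and boronate 13 then couples at the reactive C3–I bond of the chromone, the standard way of making isoflavones from 3-iodochromones.

Step 7
Reactants: 14 5,7-bis(benzyloxy)-3-[8-(benzyloxy)-2,2-dimethylchroman-5-yl]-4H-chromen-4-one
Product: 15 5,7-dihydroxy-3-(8-hydroxy-2,2-dimethylchroman-5-yl)-4H-chromen-4-one
Conditions: H2 (1 atm), Pd/C, THF/MeOH, rt
Reagents that add atoms: none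
Why: Catalytic hydrogenolysis of the three benzyl aryl ethers over palladium on carbon, which should leave the tertiary alkyl aryl ether of the chroman and the chromone C2=C3 bond intact at balloon pressure and room temperature.

Compound list
1 | 1-(benzyloxy)-4-bromo-2-fluorobenzene | Fc1cc(Br)ccc1OCc1ccccc1 | starting material
2 | [3-(benzyloxy)-6-bromo-2-fluorophenyl]lithium | [Li]c1c(F)c(OCc2ccccc2)ccc1Br | intermediate
3 | 1-[3-(benzyloxy)-6-bromo-2-fluorophenyl]ethan-1-one | CC(=O)c1c(Br)ccc(OCc2ccccc2)c1F | intermediate
4 | acetone | CC(C)=O | starting material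
5 | lithium 1-[3-(benzyloxy)-6-bromo-2-fluorophenyl]ethen-1-olate | [Li]OC(=C)c1c(Br)ccc(OCc2ccccc2)c1F | intermediate
6 | lithium 4-[3-(benzyloxy)-6-bromo-2-fluorophenyl]-2-methyl-4-oxobutan-2-olate | [Li]OC(C)(C)CC(=O)c1c(Br)ccc(OCc2ccccc2)c1F | intermediate
7 | 8-(benzyloxy)-5-bromo-2,2-dimethylchroman-4-one | CC1(C)CC(=O)c2c(Br)ccc(OCc3ccccc3)c2O1 | intermediate
8 | 8-(benzyloxy)-5-bromo-2,2-dimethylchromane | CC1(C)CCc2c(Br)ccc(OCc3ccccc3)c2O1 | intermediate
9 | 1-(2,4,6-trihydroxyphenyl)ethan-1-one | CC(=O)c1c(O)cc(O)cc1O | starting material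
10 | 1-[2,4-bis(benzyloxy)-6-hydroxyphenyl]ethan-1-one | CC(=O)c1c(O)cc(OCc2ccccc2)cc1OCc1ccccc1 | intermediate
11 | (E)-1-[2,4-bis(benzyloxy)-6-hydroxyphenyl]-3-(dimethylamino)prop-2-en-1-one | CN(C)/C=C/C(=O)c1c(O)cc(OCc2ccccc2)cc1OCc1ccccc1 | intermediate
12 | 5,7-bis(benzyloxy)-3-iodo-4H-chromen-4-one | O=c1c(I)coc2cc(OCc3ccccc3)cc(OCc3ccccc3)c12 | intermediate
13 | 2-[8-(benzyloxy)-2,2-dimethylchroman-5-yl]-4,4,5,5-tetramethyl-1,3,2-dioxaborolane | CC1(C)CCc2c(B3OC(C)(C)C(C)(C)O3)ccc(OCc3ccccc3)c2O1 | intermediate
14 | 5,7-bis(benzyloxy)-3-[8-(benzyloxy)-2,2-dimethylchroman-5-yl]-4H-chromen-4-one | CC1(C)CCc2c(-c3coc4cc(OCc5ccccc5)cc(OCc5ccccc5)c4c3=O)ccc(OCc3ccccc3)c2O1 | intermediate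
15 | 5,7-dihydroxy-3-(8-hydroxy-2,2-dimethylchroman-5-yl)-4H-chromen-4-one (CNP0078088.0) | CC1(C)CCc2c(-c3coc4cc(O)cc(O)c4c3=O)ccc(O)c2O1 | target

Total step count: 7
Longest linear sequence: 5 steps (steps 1, 2, 3, 6 and 7); steps 4 and 5 form the convergent branch.

Steps most likely to fail

Step 2. Retro-aldol cleavage and dehydration of the aldolate may outrun ring closure, and some alkoxide attack at the bromine-bearing ortho carbon may occur. The fallback sets out from 3 and builds the ring from the oxygen side. Fluoride is first displaced by hydroxide (KOH, DMSO/H2O, 60 °C, acidic work-up) to give 1-[3-(benzyloxy)-6-bromo-2-hydroxyphenyl]ethan-1-one F1. Kabbe condensation of this with acetone and pyrrolidine (MeOH, reflux) then proceeds by enamine aldol condensation and oxa-Michael closure of the phenol onto C2, and the route is rejoined at 7.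

Step 3. The benzyl ether may be partly cleaved in TFA, or the reduction of the peri-bromo ketone may stall. The fallback sets out from 7 and separates the two hydride transfers. NaBH4 (MeOH/THF, 0 °C) should give racemic 8-(benzyloxy)-5-bromo-2,2-dimethylchroman-4-ol F2. Its benzylic hydroxyl is then removed with Et3SiH and BF3·OEt2 (CH2Cl2, −78 → 0 °C), a short and cold exposure to acid, and the route is rejoined at 8.

Step 6. Borylation of the hindered, electron-rich bromide may be slow, and the boronate may suffer protodeboronation or homocoupling under the aqueous base. The fallback sets out from 8 and uses a Negishi coupling instead. Bromine–lithium exchange (n-BuLi, THF, −78 °C) should give [8-(benzyloxy)-2,2-dimethylchroman-5-yl]lithium F3. ZnCl2 converts it into [8-(benzyloxy)-2,2-dimethylchroman-5-yl]zinc chloride F4. Coupling with 12 under Pd(PPh3)4 (THF, rt to 50 °C, anhydrous and base-free) rejoins the route at 14.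

Further compounds
F1 | step 2 | 1-[3-(benzyloxy)-6-bromo-2-hydroxyphenyl]ethan-1-one | CC(=O)c1c(Br)ccc(OCc2ccccc2)c1O
F2 | step 3 | 8-(benzyloxy)-5-bromo-2,2-dimethylchroman-4-ol (racemic) | CC1(C)CC(O)c2c(Br)ccc(OCc3ccccc3)c2O1
F3 | step 6 | [8-(benzyloxy)-2,2-dimethylchroman-5-yl]lithium | [Li]c1ccc(OCc2ccccc2)c2OC(C)(C)CCc12
F4 | step 6 | [8-(benzyloxy)-2,2-dimethylchroman-5-yl]zinc chloride | Cl[Zn]c1ccc(OCc2ccccc2)c2OC(C)(C)CCc12
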